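The runs were generated by integration on assumed constants; noise was put on by code.

Begin with the easy count. We take double product to carry two partners per substrate, so a charge of 1.00 equiv can fill a fraction p = 50.0 % of the sites, and p is also the ceiling on double product. As the zero of the scale we let the two sites fill independently. Then a fraction p squared of the substrate is doubly coupled, and this p squared, the statistical double S, is 25.0 % here.

- red: substrate 0.22 M; coupling partner 2 equiv; run made earlier
- flask: substrate 0.22 M; coupling partner 1.00 equiv; time 10 min

red run (percent of the substrate charged)

| time / min | double product / % | triple product / % | substrate / % |
|---|---|---|---|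
| 0.833 | 15.1 | 7.4 | 42.3 |
| 1.50 | 22.1 | 11.0 | 29.5 |
| 2.50 | 29.0 | 13.6 | 20.3 |
| 3.00 | 36.8 | 10.4 | 16.9 |

(scatter of a reading: 1 percentage point)



- equivalents of coupling partner to substrate, everything else as given, that leave most double product at 10 min
- the amount of double product then, in percent of the substrate charged
- the amount of double product with the amounts as given

Now the curve of this flask. The first red reading gives a logarithmic slope, averaged up to that reading, of 1.03 min⁻¹ for substrate, so with this charge we expect about 0.516 min⁻¹ early on. For this flask the zero sets the substrate level at (1−p) squared, 25.0 %, with 50.0 % coupled once. Held constant, that slope reaches the level in 2.68 min, which is earlier than 10 min, and we expect the knee somewhat later, with the slope flattening as partner is used.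

The red run tests the zero. Its last substrate reading, 16.9 %, taken on the terms of the zero, gives q = 58.9 % of sites filled, and q squared is 34.7 %, yet double plus triple reads 47.2 %, a factor 1.36 as read. So our own reckoning puts double plus triple in this flask near 34.0 %.

The forecast gave 26 % (17 % to 33 %) of double product alone, and a best dose of 2.3 equiv (1.9 equiv to 3 equiv) giving 76 % (64 % to 86 %), warning: “Too much excess pushes double into triple.”

The flask gives 29.2 %; the best dose is 2.27 equiv, giving 59.9 %, which is 16 percentage points under the forecast.

    coupling partner + double product ⇌ triple product + by-product (K = 1.44, k = 0.113 L mol⁻¹ s⁻¹)
    triple product ⇌ isomer of the product (K = 0.332, k = 0.0265 s⁻¹)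
    coupling partner + mono adduct → double product + by-product (k = 0.0658 L mol⁻¹ s⁻¹)
    coupling partner + triple product → over-reaction product (k = 0.0386 L mol⁻¹ s⁻¹)
    substrate + coupling partner → mono adduct + by-product (k = 0.0512 L mol⁻¹ s⁻¹)

The flask ends 4.2 points above S. Run without the way back from triple product + by-product, this flask holds 13.7 % of double product, and without the way back from isomer of the product 17.6 %, both under S. The first of these returns is the largest single effect on double product here, and it acts together with the second.

In the neighbour flask with 0.250 equiv of coupling partner, p is 12.5 %, so S is 1.56 %. That flask gives 3.01 % of double product.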